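**Retrosynthetic overview**
1. Target 14 ⇐ hydrogenolysis of tribenzyl ether 13 ⇐ hydrolytic ring opening and decarboxylation of the (6R)-4-hydroxy-5,6-dihydro-2-pyranone 11. The lactone carbonyl is a traceless carbon, the ring oxygen becomes the C5 carbinol oxygen and ring C4 becomes the C3 ketone.
2. 11 ⇐ enantioselective Ru-catalysed hydrogenation of the C5=C6 bond of the flat, pseudo-aromatic 2-pyranone 10. This is the key step: it breaks the pyranone aromaticity and sets the only stereocentre.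
3. 10 ⇐ triacetic acid lactone 1, by C–C bond formation at its two nucleophilic sites: C3 (reductive alkylation with O-benzylvanillin 2) and the 6-methyl group (dianion alkylation with benzylic bromide 8, made from 5-hydroxyvanillin 5).
4. Rings: no ring is formed. Both benzene rings and the pyranone ring are bought, and the pyranone ring is opened at the end.

Assumption: 1, 2 and 5 are bought; the (S)-MeO-BIPHEP ligand is taken to give the (6R)-lactone by analogy with 3,6-dialkyl-4-hydroxy-2-pyranones, and if the measured sense is opposite the (R)-ligand is used with nothing else changed.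

**Route**

Step 1
Reactants: 1 4-hydroxy-6-methyl-2H-pyran-2-one (triacetic acid lactone); 2 4-(benzyloxy)-3-methoxybenzaldehyde (O-benzylvanillin)
Product: 4 3-[4-(benzyloxy)-3-methoxybenzyl]-4-hydroxy-6-methyl-2H-pyran-2-one, via arylidene-dione 3 (not isolated)
Conditions: Hantzsch ester (1.1 equiv), L-proline (20 mol %), EtOH, 25→50 °C
Reagents that add atoms: none
Why: Knoevenagel condensation at the nucleophilic C3 of the 4-hydroxy-2-pyranone gives arylidene dione 3, which the Hantzsch ester reduces by hydride transfer before a second pyranone can add (organocatalytic three-component reductive alkylation).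

Step 2
Reactants: 5 3,4-dihydroxy-5-methoxybenzaldehyde (5-hydroxyvanillin)
Product: 6 3,4-bis(benzyloxy)-5-methoxybenzaldehyde
Conditions: BnBr (2.3 equiv), K2CO3, DMF, 60 °C, N2
Reagents that add atoms: benzyl bromide, BrCc1ccccc1
Why: Williamson ether synthesis on both catechol hydroxyls; benzyl ethers survive LDA and the Ru hydrogenation and come off by hydrogenolysis at the end.

Step 3
Reactants: 6 3,4-bis(benzyloxy)-5-methoxybenzaldehyde
Product: 7 [3,4-bis(benzyloxy)-5-methoxyphenyl]methanol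
Conditions: NaBH4, MeOH/THF, 0 °C
Reagents that add atoms: none
Why: Borohydride reduction of an aryl aldehyde to the benzylic alcohol; nothing else in 6 is reducible.

Step 4
Reactants: 7 [3,4-bis(benzyloxy)-5-methoxyphenyl]methanol
Product: 8 1,2-bis(benzyloxy)-5-(bromomethyl)-3-methoxybenzene
Conditions: PBr3 (0.4 equiv), Et2O, 0 °C; used crude at once
Reagents that add atoms: phosphorus tribromide, BrP(Br)Br
Why: Bromination of a benzylic alcohol through its phosphite ester (SN2); the electron-rich bromide is not chromatographed.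

Step 5
Reactants: 4 3-[4-(benzyloxy)-3-methoxybenzyl]-4-hydroxy-6-methyl-2H-pyran-2-one; 8 1,2-bis(benzyloxy)-5-(bromomethyl)-3-methoxybenzene
Product: 10 3-[4-(benzyloxy)-3-methoxybenzyl]-6-{2-[3,4-bis(benzyloxy)-5-methoxyphenyl]ethyl}-4-hydroxy-2H-pyran-2-one, via dilithio dianion 9 (not isolated)
Conditions: LDA (commercial solution, 2.3 equiv), THF/DMPU, −78 °C, 1 h; then 8 (0.9 equiv), −78→−30 °C; 1 M HCl quench
Reagents that add atoms: none
Why: Lateral metalation: LDA removes the acidic 4-OH proton and then a proton of the vinylogous 6-methyl group, and dianion 9 is alkylated by the benzylic bromide at the last-formed, most basic carbon (SN2), C3 being blocked.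

Step 6
Reactants: 10 3-[4-(benzyloxy)-3-methoxybenzyl]-6-{2-[3,4-bis(benzyloxy)-5-methoxyphenyl]ethyl}-4-hydroxy-2H-pyran-2-one
Product: 11 (6R)-3-[4-(benzyloxy)-3-methoxybenzyl]-6-{2-[3,4-bis(benzyloxy)-5-methoxyphenyl]ethyl}-4-hydroxy-5,6-dihydro-2H-pyran-2-one
Conditions: [Ru(OAc)2((S)-MeO-BIPHEP)] (1 mol %), HBF4·OEt2 (2 mol %), H2 (60 bar), MeOH/CH2Cl2, 60 °C
Reagents that add atoms: none
Why: Ru-catalysed asymmetric hydrogenation of a 3,6-disubstituted 4-hydroxy-2-pyranone, a known substrate class: the enolised β-keto-lactone anchors on cationic Ru and H2 adds to one face of C5=C6, which sets C6 as R; the tetrasubstituted C3=C4 enol and the benzyl ethers are not reduced.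

Step 7
Reactants: 11 (6R)-3-[4-(benzyloxy)-3-methoxybenzyl]-6-{2-[3,4-bis(benzyloxy)-5-methoxyphenyl]ethyl}-4-hydroxy-5,6-dihydro-2H-pyran-2-one
Product: 13 (5R)-1-[4-(benzyloxy)-3-methoxyphenyl]-7-[3,4-bis(benzyloxy)-5-methoxyphenyl]-5-hydroxyheptan-3-one, via β-keto acid 12 (not isolated)
Conditions: 1,4-dioxane/H2O (1:1), 95 °C, N2, 2–4 h
Reagents that add atoms: none
Why: Neutral hydrolytic ring opening of the β-keto-δ-lactone through its keto tautomer gives β-keto acid 12, which loses CO2 at this temperature (ketonic hydrolysis of a β-keto ester); the C–O bond at the stereocentre is never broken, so the R configuration is kept, and the absence of base avoids retro-aldol cleavage.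

Step 8
Reactants: 13 (5R)-1-[4-(benzyloxy)-3-methoxyphenyl]-7-[3,4-bis(benzyloxy)-5-methoxyphenyl]-5-hydroxyheptan-3-one
Product: 14 (5R)-7-(3,4-dihydroxy-5-methoxyphenyl)-5-hydroxy-1-(4-hydroxy-3-methoxyphenyl)heptan-3-one
Conditions: H2 (1 atm), 10 % Pd/C, EtOAc/MeOH, rt, then work-up under N2
Reagents that add atoms: none
Why: Hydrogenolysis of the three aryl benzyl ethers under neutral conditions leaves the aliphatic ketone and the β-hydroxyl untouched.

**Compound list**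
1 | 4-hydroxy-6-methyl-2H-pyran-2-one (triacetic acid lactone) | CC1=CC(O)=CC(=O)O1 | starting material
2 | 4-(benzyloxy)-3-methoxybenzaldehyde | COc1cc(C=O)ccc1OCc1ccccc1 | starting material
3 | 3-[4-(benzyloxy)-3-methoxybenzylidene]-6-methyl-2H-pyran-2,4(3H)-dione | CC1=CC(=O)C(=Cc2ccc(OCc3ccccc3)c(OC)c2)C(=O)O1 | intermediate (not isolated)
4 | 3-[4-(benzyloxy)-3-methoxybenzyl]-4-hydroxy-6-methyl-2H-pyran-2-one | CC1=CC(O)=C(Cc2ccc(OCc3ccccc3)c(OC)c2)C(=O)O1 | intermediate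
5 | 3,4-dihydroxy-5-methoxybenzaldehyde | COc1cc(C=O)cc(O)c1O | starting material
6 | 3,4-bis(benzyloxy)-5-methoxybenzaldehyde | COc1cc(C=O)cc(OCc2ccccc2)c1OCc1ccccc1 | intermediate
7 | [3,4-bis(benzyloxy)-5-methoxyphenyl]methanol | COc1cc(CO)cc(OCc2ccccc2)c1OCc1ccccc1 | intermediate
8 | 1,2-bis(benzyloxy)-5-(bromomethyl)-3-methoxybenzene | COc1cc(CBr)cc(OCc2ccccc2)c1OCc1ccccc1 | intermediate
9 | dilithio dianion of 4 (4-O-lithio, 6-lithiomethyl) | [Li]CC1=CC(O[Li])=C(Cc2ccc(OCc3ccccc3)c(OC)c2)C(=O)O1 | intermediate (not isolated)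
10 | 3-[4-(benzyloxy)-3-methoxybenzyl]-6-{2-[3,4-bis(benzyloxy)-5-methoxyphenyl]ethyl}-4-hydroxy-2H-pyran-2-one | O=C1OC(CCc2cc(OCc3ccccc3)c(OCc3ccccc3)c(OC)c2)=CC(O)=C1Cc1ccc(OCc2ccccc2)c(OC)c1 | intermediate
11 | (6R)-3-[4-(benzyloxy)-3-methoxybenzyl]-6-{2-[3,4-bis(benzyloxy)-5-methoxyphenyl]ethyl}-4-hydroxy-5,6-dihydro-2H-pyran-2-one | O=C1O[C@H](CCc2cc(OCc3ccccc3)c(OCc3ccccc3)c(OC)c2)CC(O)=C1Cc1ccc(OCc2ccccc2)c(OC)c1 | intermediate
12 | (5R)-2-[4-(benzyloxy)-3-methoxybenzyl]-7-[3,4-bis(benzyloxy)-5-methoxyphenyl]-5-hydroxy-3-oxoheptanoic acid (C2 epimers) | OC(=O)C(Cc1ccc(OCc2ccccc2)c(OC)c1)C(=O)C[C@H](O)CCc1cc(OCc2ccccc2)c(OCc2ccccc2)c(OC)c1 | intermediate (not isolated)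
13 | (5R)-1-[4-(benzyloxy)-3-methoxyphenyl]-7-[3,4-bis(benzyloxy)-5-methoxyphenyl]-5-hydroxyheptan-3-one | COc1cc(CCC(=O)C[C@H](O)CCc2cc(OCc3ccccc3)c(OCc3ccccc3)c(OC)c2)ccc1OCc1ccccc1 | intermediate
14 | (5R)-7-(3,4-dihydroxy-5-methoxyphenyl)-5-hydroxy-1-(4-hydroxy-3-methoxyphenyl)heptan-3-one | COc1cc(CCC(=O)C[C@H](O)CCc2cc(O)c(O)c(OC)c2)ccc1O | target

**Totals**
Total step count: 8. Longest linear sequence: 7 steps (5 → 6 → 7 → 8 → 10 → 11 → 13 → 14).

**Three steps most likely to fail**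

Step 6 (asymmetric pyranone hydrogenation). The bulky tris-benzyloxy substrate may react slowly or give insufficient ee. The fallback sets the stereocentre by β-keto ester hydrogenation instead; it sets out from bromide 8 and comes back at 11. The dianion of methyl acetoacetate (LDA, 2 equiv, THF, 0 °C) is alkylated with 8 to give methyl 5-[3,4-bis(benzyloxy)-5-methoxyphenyl]-3-oxopentanoate F1. Noyori hydrogenation (RuCl2[(R)-BINAP], H2, MeOH) gives methyl (3R)-5-[3,4-bis(benzyloxy)-5-methoxyphenyl]-3-hydroxypentanoate F2. Cross-Claisen condensation with excess lithium tert-butyl acetate (THF, −78→−20 °C) gives tert-butyl (5R)-7-[3,4-bis(benzyloxy)-5-methoxyphenyl]-5-hydroxy-3-oxoheptanoate F3. TFA in CH2Cl2 closes it to (6R)-6-{2-[3,4-bis(benzyloxy)-5-methoxyphenyl]ethyl}dihydro-2H-pyran-2,4(3H)-dione F4. Reductive alkylation of F4 with aldehyde 2 and Hantzsch ester/proline, through (6R)-3-[4-(benzyloxy)-3-methoxybenzylidene]-6-{2-[3,4-bis(benzyloxy)-5-methoxyphenyl]ethyl}dihydro-2H-pyran-2,4(3H)-dione F5, gives 11.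

Step 5 (dianion alkylation). Risks are over-alkylation, O-alkylation and decomposition of the labile bromide 8. The fallback replaces the SN2 step by aldol condensation and alkene reduction; it sets out from 4 (through dianion 9) and aldehyde 6 and comes back at 10. Addition of 6 to 9 at −78 °C gives the aldol adduct 3-[4-(benzyloxy)-3-methoxybenzyl]-6-{2-[3,4-bis(benzyloxy)-5-methoxyphenyl]-2-hydroxyethyl}-4-hydroxy-2H-pyran-2-one F6. Dehydration (TsOH, toluene, 80 °C) gives 3-[4-(benzyloxy)-3-methoxybenzyl]-6-[(E)-2-[3,4-bis(benzyloxy)-5-methoxyphenyl]ethenyl]-4-hydroxy-2H-pyran-2-one F7. Hydrogenation of only the exocyclic C=C with RhCl(PPh3)3/H2 (benzene/EtOH) gives 10. This fallback also makes steps 3 and 4 unnecessary.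

Step 7 (decarboxylative ring opening). The lipophilic enol lactone may open slowly in aqueous dioxane, and prolonged heating risks dehydration of the β-hydroxy ketone to the enone. The fallback moves the deprotection ahead so that the ring opening is the last step, run on a water-soluble substrate; it sets out from 11 and comes back at 14. Hydrogenolysis of 11 (H2, Pd/C, EtOAc/MeOH) gives (6R)-6-[2-(3,4-dihydroxy-5-methoxyphenyl)ethyl]-4-hydroxy-3-(4-hydroxy-3-methoxybenzyl)-5,6-dihydro-2H-pyran-2-one F8. Heating F8 in degassed water (90 °C, N2) opens it to (5R)-7-(3,4-dihydroxy-5-methoxyphenyl)-5-hydroxy-2-(4-hydroxy-3-methoxybenzyl)-3-oxoheptanoic acid F9, which loses CO2 to give 14.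

**Further compounds**
F1 | step 6 | methyl 5-[3,4-bis(benzyloxy)-5-methoxyphenyl]-3-oxopentanoate | COC(=O)CC(=O)CCc1cc(OCc2ccccc2)c(OCc2ccccc2)c(OC)c1
F2 | step 6 | methyl (3R)-5-[3,4-bis(benzyloxy)-5-methoxyphenyl]-3-hydroxypentanoate | COC(=O)C[C@H](O)CCc1cc(OCc2ccccc2)c(OCc2ccccc2)c(OC)c1
F3 | step 6 | tert-butyl (5R)-7-[3,4-bis(benzyloxy)-5-methoxyphenyl]-5-hydroxy-3-oxoheptanoate | CC(C)(C)OC(=O)CC(=O)C[C@H](O)CCc1cc(OCc2ccccc2)c(OCc2ccccc2)c(OC)c1
F4 | step 6 | (6R)-6-{2-[3,4-bis(benzyloxy)-5-methoxyphenyl]ethyl}dihydro-2H-pyran-2,4(3H)-dione | O=C1CC(=O)C[C@@H](CCc2cc(OCc3ccccc3)c(OCc3ccccc3)c(OC)c2)O1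
F5 | step 6 | (6R)-3-[4-(benzyloxy)-3-methoxybenzylidene]-6-{2-[3,4-bis(benzyloxy)-5-methoxyphenyl]ethyl}dihydro-2H-pyran-2,4(3H)-dione | O=C1O[C@H](CCc2cc(OCc3ccccc3)c(OCc3ccccc3)c(OC)c2)CC(=O)C1=Cc1ccc(OCc2ccccc2)c(OC)c1
F6 | step 5 | 3-[4-(benzyloxy)-3-methoxybenzyl]-6-{2-[3,4-bis(benzyloxy)-5-methoxyphenyl]-2-hydroxyethyl}-4-hydroxy-2H-pyran-2-one (racemic carbinol) | O=C1OC(CC(O)c2cc(OCc3ccccc3)c(OCc3ccccc3)c(OC)c2)=CC(O)=C1Cc1ccc(OCc2ccccc2)c(OC)c1
F7 | step 5 | 3-[4-(benzyloxy)-3-methoxybenzyl]-6-[(E)-2-[3,4-bis(benzyloxy)-5-methoxyphenyl]ethenyl]-4-hydroxy-2H-pyran-2-one | O=C1OC(/C=C/c2cc(OCc3ccccc3)c(OCc3ccccc3)c(OC)c2)=CC(O)=C1Cc1ccc(OCc2ccccc2)c(OC)c1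
F8 | step 7 | (6R)-6-[2-(3,4-dihydroxy-5-methoxyphenyl)ethyl]-4-hydroxy-3-(4-hydroxy-3-methoxybenzyl)-5,6-dihydro-2H-pyran-2-one | O=C1O[C@H](CCc2cc(O)c(O)c(OC)c2)CC(O)=C1Cc1ccc(O)c(OC)c1
F9 | step 7 | (5R)-7-(3,4-dihydroxy-5-methoxyphenyl)-5-hydroxy-2-(4-hydroxy-3-methoxybenzyl)-3-oxoheptanoic acid | OC(=O)C(Cc1ccc(O)c(OC)c1)C(=O)C[C@H](O)CCc1cc(O)c(O)c(OC)c1
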